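**Plan**
- Retrosynthetic cuts, in order: the five O-protecting groups; the C4–C4a bond of the pyranone (ring C); the C2–O1 enol ether bond (phenol plus arylpropiolate); then in the side chain the carbinol C–CH3 bond, the exocyclic C=C bond to the ring A aldehyde, and one C–CH3 bond of the gem-dimethyl carbon.
- Enabling feature: ring A enters the closure as a 4-alkyl-3,5-bis(benzyloxy)phenyl ether whose two carbons ortho to the ether oxygen are equivalent. Whichever becomes C4a, the cyclohexylmethyl carbon sits at C6 between the C5 and C7 oxygens, and three oxygen donors make that carbon nucleophilic enough for acylation.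
- Forward order: the ring A aldehyde is made and condensed with the cuprate-derived enolate of the cyclohexanone (carbocycle intact from 3-methylcyclohexenone). After the side chain is finished, the phenol is joined through oxygen to the ring B propiolate, ring C is closed last, and the protecting groups are removed.
- Stereochemistry: the carbinol centre (S) comes from catalyst-controlled Re-face methyl addition to the enone carbonyl; the neighbouring CH centre (S) is relayed from it by hydroxyl-directed hydrogenation; neither is touched afterwards.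

Key step: step 13

Assumption: the sense of induction of the titanium bis(sulfonamide) diol catalyst on enone 10 is taken by analogy with other α-substituted enones, so the ligand antipode is defined by its outcome (methyl to the Re face of C1); both antipodes are accessible from the enantiomers of trans-1,2-diaminocyclohexane and camphor-10-sulfonyl chloride.

**Route**

Step 1
Reactants: 1 3,5-bis(benzyloxy)phenol
Product: 2 1,3-bis(benzyloxy)-5-(triisopropylsilyloxy)benzene
Conditions: TIPSCl, imidazole, DMF, rt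
Reagents that add atoms: chlorotriisopropylsilane (TIPSCl), `CC(C)[Si](Cl)(C(C)C)C(C)C`
Why: Imidazole-promoted silylation of the phenol gives a bulky aryl silyl ether that masks the oxygen later needed as nucleophile and neither directs nor tolerates metalation next to it.

Step 2
Reactants: 2 1,3-bis(benzyloxy)-5-(triisopropylsilyloxy)benzene
Product: 4 2,6-bis(benzyloxy)-4-(triisopropylsilyloxy)benzaldehyde, via aryllithium 3 (not isolated)
Conditions: n-BuLi, THF, 0 °C; then DMF, −78 °C to rt; aq NH4Cl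
Reagents that add atoms: N,N-dimethylformamide (DMF), `CN(C)C=O`
Why: Directed ortho-metalation removes the proton flanked by the two coordinating benzyloxy groups (lithium ends para to the silyl ether, so no silyl migration is possible) and formylation of the aryllithium with DMF gives the aldehyde.

Step 3
Reactants: 5 3-methylcyclohex-2-en-1-one; 4 2,6-bis(benzyloxy)-4-(triisopropylsilyloxy)benzaldehyde
Product: 8 2-{[2,6-bis(benzyloxy)-4-(triisopropylsilyloxy)phenyl](hydroxy)methyl}-3,3-dimethylcyclohexan-1-one (mixture of diastereomers), via lithium enolate 6 (not isolated), via chlorozinc enolate 7 (not isolated)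
Conditions: Me2CuLi (from MeLi and CuI), Et2O, 0 °C; ZnCl2, THF, −78 °C; then 4, −78 to −30 °C; aq NH4Cl
Reagents that add atoms: lithium dimethylcuprate (Me2CuLi), `[Li+].C[Cu-]C`
Why: Tandem conjugate addition–aldol reaction: the Gilman reagent builds the gem-dimethyl carbon and leaves the enolate regiodefined at C2, which after transmetalation to zinc adds to the aldehyde; the two new stereocentres are uncontrolled and disappear in step 4.

Step 4
Reactants: 8 2-{[2,6-bis(benzyloxy)-4-(triisopropylsilyloxy)phenyl](hydroxy)methyl}-3,3-dimethylcyclohexan-1-one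
Product: 10 (2Z)-2-{[2,6-bis(benzyloxy)-4-(triisopropylsilyloxy)phenyl]methylidene}-3,3-dimethylcyclohexan-1-one, via mesylate 9 (not isolated)
Conditions: MsCl, Et3N, CH2Cl2, 0 °C; then DBU, rt
Reagents that add atoms: none
Why: Mesylation and base-induced β-elimination (E1cB, helped by the electron-rich benzylic position) complete the aldol condensation; the Z alkene is expected because the E isomer would press the 2,6-disubstituted aryl group against the gem-dimethyl carbon, and the geometry has no consequence once this carbon becomes CH2.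

Step 5
Reactants: 10 (2Z)-2-{[2,6-bis(benzyloxy)-4-(triisopropylsilyloxy)phenyl]methylidene}-3,3-dimethylcyclohexan-1-one
Product: 11 (1S,2Z)-2-{[2,6-bis(benzyloxy)-4-(triisopropylsilyloxy)phenyl]methylidene}-1,3,3-trimethylcyclohexan-1-ol
Conditions: Me2Zn, Ti(OiPr)4, trans-1,2-bis(2-hydroxycamphor-10-sulfonamido)cyclohexane (10 mol %), toluene–hexane, rt; aq NH4Cl
Reagents that add atoms: dimethylzinc (Me2Zn), `C[Zn]C`
Why: Catalytic enantioselective 1,2-addition of a dialkylzinc to an α-substituted conjugated ketone: the chiral titanium bis(sulfonamide) diol complex activates the carbonyl, tells the alkylidene-bearing sp2 carbon from the ring CH2 and delivers methyl to the Re face of C1, which sets the tertiary carbinol as S.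

Step 6
Reactants: 11 (1S,2Z)-2-{[2,6-bis(benzyloxy)-4-(triisopropylsilyloxy)phenyl]methylidene}-1,3,3-trimethylcyclohexan-1-ol
Product: 12 (1S,2S)-2-{[2,6-bis(benzyloxy)-4-(triisopropylsilyloxy)phenyl]methyl}-1,3,3-trimethylcyclohexan-1-ol
Conditions: H2 (1 atm), [Ir(cod)(PCy3)(py)]PF6 (10 mol %), CH2Cl2, rt
Reagents that add atoms: none
Why: Hydroxyl-directed homogeneous hydrogenation: the tertiary OH binds the cationic iridium centre and both hydrogens are delivered to the alkene face cis to it, so the new C2–H ends cis to OH and the arylmethyl group trans (2S), while benzyl and silyl ethers are inert to this catalyst.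

Step 7
Reactants: 12 (1S,2S)-2-{[2,6-bis(benzyloxy)-4-(triisopropylsilyloxy)phenyl]methyl}-1,3,3-trimethylcyclohexan-1-ol
Product: 13 (1S,2S)-2-{[2,6-bis(benzyloxy)-4-hydroxyphenyl]methyl}-1,3,3-trimethylcyclohexan-1-ol
Conditions: n-Bu4NF, THF, 0 °C; aq NH4Cl
Reagents that add atoms: none
Why: Fluoride-induced cleavage of the aryl O–Si bond (phenoxide as leaving group) frees the phenol needed for the next C–O bond, and the tertiary alcohol is unaffected.

Step 8
Reactants: 14 3,4-bis(benzyloxy)benzaldehyde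
Product: 15 1,2-bis(benzyloxy)-4-(2,2-dibromoethenyl)benzene
Conditions: CBr4, PPh3, CH2Cl2, 0 °C
Reagents that add atoms: tetrabromomethane (CBr4), `BrC(Br)(Br)Br`
Why: First stage of the Corey–Fuchs sequence, a Wittig-type dibromo-olefination of the aromatic aldehyde by the ylide formed from CBr4 and PPh3.

Step 9
Reactants: 15 1,2-bis(benzyloxy)-4-(2,2-dibromoethenyl)benzene
Product: 17 methyl 3-[3,4-bis(benzyloxy)phenyl]prop-2-ynoate, via lithium acetylide 16 (not isolated)
Conditions: n-BuLi (2.1 equiv), THF, −78 °C; then ClCO2Me, −78 °C to rt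
Reagents that add atoms: methyl chloroformate, `COC(=O)Cl`
Why: Second stage of the Corey–Fuchs sequence: bromine–lithium exchange, rearrangement to the alkyne and deprotonation give the lithium acetylide, which is C-acylated by the chloroformate.

Step 10
Reactants: 13 (1S,2S)-2-{[2,6-bis(benzyloxy)-4-hydroxyphenyl]methyl}-1,3,3-trimethylcyclohexan-1-ol; 17 methyl 3-[3,4-bis(benzyloxy)phenyl]prop-2-ynoate
Product: 18 methyl (2Z)-3-[3,5-bis(benzyloxy)-4-{[(1S,2S)-2-hydroxy-2,6,6-trimethylcyclohexyl]methyl}phenoxy]-3-[3,4-bis(benzyloxy)phenyl]prop-2-enoate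
Conditions: K2CO3, DMF, 70 °C
Reagents that add atoms: none
Why: Oxa-Michael addition of the phenoxide to the β-carbon of the ynoate, where protonation trans to the entering oxygen (anti addition) places aryloxy and ester groups cis (Z); K2CO3 does not deprotonate the tertiary alcohol, so only the phenol adds.

Step 11
Reactants: 18 methyl (2Z)-3-[3,5-bis(benzyloxy)-4-{[(1S,2S)-2-hydroxy-2,6,6-trimethylcyclohexyl]methyl}phenoxy]-3-[3,4-bis(benzyloxy)phenyl]prop-2-enoate
Product: 19 methyl (2Z)-3-[3,5-bis(benzyloxy)-4-{[(1S,2S)-2,6,6-trimethyl-2-(triethylsilyloxy)cyclohexyl]methyl}phenoxy]-3-[3,4-bis(benzyloxy)phenyl]prop-2-enoate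
Conditions: TESOTf, 2,6-lutidine, CH2Cl2, −78 to 0 °C
Reagents that add atoms: triethylsilyl trifluoromethanesulfonate (TESOTf), `CC[Si](CC)(CC)OS(=O)(=O)C(F)(F)F`
Why: Silyl triflate with a hindered pyridine base silylates even a tertiary alcohol, and the ether shields the C–O bond from the acylating agent in step 13.

Step 12
Reactants: 19 methyl (2Z)-3-[3,5-bis(benzyloxy)-4-{[(1S,2S)-2,6,6-trimethyl-2-(triethylsilyloxy)cyclohexyl]methyl}phenoxy]-3-[3,4-bis(benzyloxy)phenyl]prop-2-enoate
Product: 20 (2Z)-3-[3,5-bis(benzyloxy)-4-{[(1S,2S)-2,6,6-trimethyl-2-(triethylsilyloxy)cyclohexyl]methyl}phenoxy]-3-[3,4-bis(benzyloxy)phenyl]prop-2-enoic acid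
Conditions: LiOH, THF–MeOH–H2O, 40 °C; then aq HCl to pH 4, 0 °C
Reagents that add atoms: lithium hydroxide (its oxygen ends in the carboxyl group), `[Li+].[OH-]`
Why: Saponification of the methyl ester by acyl substitution, as in the classical hydrolysis of β-aryloxycinnamates; the hindered tertiary silyl ether and the benzyl ethers are stable to aqueous hydroxide and to the brief cold acidification.

Step 13
Reactants: 20 (2Z)-3-[3,5-bis(benzyloxy)-4-{[(1S,2S)-2,6,6-trimethyl-2-(triethylsilyloxy)cyclohexyl]methyl}phenoxy]-3-[3,4-bis(benzyloxy)phenyl]prop-2-enoic acid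
Product: 22 5,7-bis(benzyloxy)-2-[3,4-bis(benzyloxy)phenyl]-6-{[(1S,2S)-2,6,6-trimethyl-2-(triethylsilyloxy)cyclohexyl]methyl}-4H-chromen-4-one, via acid chloride 21 (not isolated)
Conditions: 1-chloro-N,N,2-trimethylprop-1-en-1-amine, 2,6-di-tert-butyl-4-methylpyridine, CH2Cl2, 0 °C to rt
Reagents that add atoms: none
Why: The chloroenamine turns the carboxylic acid into acid chloride 21 under neutral conditions, the acyl carbon is attacked by the ring A carbon ortho to the ether oxygen, and loss of a proton to the hindered pyridine restores aromaticity, so C4–C4a forms by electrophilic aromatic substitution. The closest known reaction type is the intramolecular Friedel–Crafts acylation of 3-aryloxyacrylic (β-aryloxycinnamic) acids to chromones and flavones. Ring C closes in the 6-exo-trig mode counted from the arene carbon, the carbonyl oxygen staying outside the new ring. No stereocentre is formed and the two existing ones are remote from the reacting atoms. The step needs regioselectivity on ring A and selectivity for ring A over the catechol ring: the two ortho carbons of the 4-alkyl-3,5-bis(benzyloxy)phenoxy ring are constitutionally equivalent, so either closure puts the side chain at C6, and the Z alkene holds the acyl group beside ring A and away from the catechol ring. Three oxygen donors on ring A are the reason why no Lewis or Brønsted acid that could ionise the silylated tertiary C–O bond should be needed.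

Step 14
Reactants: 22 5,7-bis(benzyloxy)-2-[3,4-bis(benzyloxy)phenyl]-6-{[(1S,2S)-2,6,6-trimethyl-2-(triethylsilyloxy)cyclohexyl]methyl}-4H-chromen-4-one
Product: 23 5,7-bis(benzyloxy)-2-[3,4-bis(benzyloxy)phenyl]-6-{[(1S,2S)-2-hydroxy-2,6,6-trimethylcyclohexyl]methyl}-4H-chromen-4-one
Conditions: n-Bu4NF, THF, rt to 45 °C; aq NH4Cl
Reagents that add atoms: none
Why: Fluoride-mediated desilylation frees the tertiary alcohol without acid, so the carbinol cannot ionise, and the flavone and benzyl ethers are inert to fluoride.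

Step 15
Reactants: 23 5,7-bis(benzyloxy)-2-[3,4-bis(benzyloxy)phenyl]-6-{[(1S,2S)-2-hydroxy-2,6,6-trimethylcyclohexyl]methyl}-4H-chromen-4-one
Product: 24 2-(3,4-dihydroxyphenyl)-5,7-dihydroxy-6-{[(1S,2S)-2-hydroxy-2,6,6-trimethylcyclohexyl]methyl}-4H-chromen-4-one
Conditions: H2 (1 atm), 10% Pd/C, EtOAc–MeOH, rt
Reagents that add atoms: none
Why: Heterogeneous hydrogenolysis cleaves the four benzylic C–O bonds under neutral conditions that should leave the flavone C2=C3 bond, the tertiary alcohol and both stereocentres unchanged if the reaction is stopped at full debenzylation.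

**Compound list**

1 | 3,5-bis(benzyloxy)phenol | `Oc1cc(OCc2ccccc2)cc(OCc2ccccc2)c1` | starting material
2 | 1,3-bis(benzyloxy)-5-(triisopropylsilyloxy)benzene | `CC(C)[Si](Oc1cc(OCc2ccccc2)cc(OCc2ccccc2)c1)(C(C)C)C(C)C` | intermediate
3 | [2,6-bis(benzyloxy)-4-(triisopropylsilyloxy)phenyl]lithium | `[Li]c1c(OCc2ccccc2)cc(O[Si](C(C)C)(C(C)C)C(C)C)cc1OCc1ccccc1` | intermediate
4 | 2,6-bis(benzyloxy)-4-(triisopropylsilyloxy)benzaldehyde | `O=Cc1c(OCc2ccccc2)cc(O[Si](C(C)C)(C(C)C)C(C)C)cc1OCc1ccccc1` | intermediate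
5 | 3-methylcyclohex-2-en-1-one | `CC1=CC(=O)CCC1` | starting material
6 | lithium 3,3-dimethylcyclohex-1-en-1-olate | `[Li]OC1=CC(C)(C)CCC1` | intermediate
7 | chlorozinc 3,3-dimethylcyclohex-1-en-1-olate | `Cl[Zn]OC1=CC(C)(C)CCC1` | intermediate
8 | 2-{[2,6-bis(benzyloxy)-4-(triisopropylsilyloxy)phenyl](hydroxy)methyl}-3,3-dimethylcyclohexan-1-one (mixture of diastereomers) | `O=C1CCCC(C)(C)C1C(O)c1c(OCc2ccccc2)cc(O[Si](C(C)C)(C(C)C)C(C)C)cc1OCc1ccccc1` | intermediate
9 | [2,6-bis(benzyloxy)-4-(triisopropylsilyloxy)phenyl](2,2-dimethyl-6-oxocyclohexyl)methyl methanesulfonate (mixture of diastereomers) | `O=C1CCCC(C)(C)C1C(OS(C)(=O)=O)c1c(OCc2ccccc2)cc(O[Si](C(C)C)(C(C)C)C(C)C)cc1OCc1ccccc1` | intermediate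
10 | (2Z)-2-{[2,6-bis(benzyloxy)-4-(triisopropylsilyloxy)phenyl]methylidene}-3,3-dimethylcyclohexan-1-one | `O=C1CCCC(C)(C)/C1=C/c1c(OCc2ccccc2)cc(O[Si](C(C)C)(C(C)C)C(C)C)cc1OCc1ccccc1` | intermediate
11 | (1S,2Z)-2-{[2,6-bis(benzyloxy)-4-(triisopropylsilyloxy)phenyl]methylidene}-1,3,3-trimethylcyclohexan-1-ol | `CC1(C)CCC[C@](C)(O)/C1=C\c1c(OCc2ccccc2)cc(O[Si](C(C)C)(C(C)C)C(C)C)cc1OCc1ccccc1` | intermediate
12 | (1S,2S)-2-{[2,6-bis(benzyloxy)-4-(triisopropylsilyloxy)phenyl]methyl}-1,3,3-trimethylcyclohexan-1-ol | `CC1(C)CCC[C@](C)(O)[C@H]1Cc1c(OCc2ccccc2)cc(O[Si](C(C)C)(C(C)C)C(C)C)cc1OCc1ccccc1` | intermediate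
13 | (1S,2S)-2-{[2,6-bis(benzyloxy)-4-hydroxyphenyl]methyl}-1,3,3-trimethylcyclohexan-1-ol | `CC1(C)CCC[C@](C)(O)[C@H]1Cc1c(OCc2ccccc2)cc(O)cc1OCc1ccccc1` | intermediate
14 | 3,4-bis(benzyloxy)benzaldehyde | `O=Cc1ccc(OCc2ccccc2)c(OCc2ccccc2)c1` | starting material
15 | 1,2-bis(benzyloxy)-4-(2,2-dibromoethenyl)benzene | `BrC(Br)=Cc1ccc(OCc2ccccc2)c(OCc2ccccc2)c1` | intermediate
16 | {[3,4-bis(benzyloxy)phenyl]ethynyl}lithium | `[Li]C#Cc1ccc(OCc2ccccc2)c(OCc2ccccc2)c1` | intermediate
17 | methyl 3-[3,4-bis(benzyloxy)phenyl]prop-2-ynoate | `COC(=O)C#Cc1ccc(OCc2ccccc2)c(OCc2ccccc2)c1` | intermediate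
18 | methyl (2Z)-3-[3,5-bis(benzyloxy)-4-{[(1S,2S)-2-hydroxy-2,6,6-trimethylcyclohexyl]methyl}phenoxy]-3-[3,4-bis(benzyloxy)phenyl]prop-2-enoate | `CC1(C)CCC[C@](C)(O)[C@H]1Cc1c(OCc2ccccc2)cc(O/C(=C\C(=O)OC)c2ccc(OCc3ccccc3)c(OCc3ccccc3)c2)cc1OCc1ccccc1` | intermediate
19 | methyl (2Z)-3-[3,5-bis(benzyloxy)-4-{[(1S,2S)-2,6,6-trimethyl-2-(triethylsilyloxy)cyclohexyl]methyl}phenoxy]-3-[3,4-bis(benzyloxy)phenyl]prop-2-enoate | `CC1(C)CCC[C@](C)(O[Si](CC)(CC)CC)[C@H]1Cc1c(OCc2ccccc2)cc(O/C(=C\C(=O)OC)c2ccc(OCc3ccccc3)c(OCc3ccccc3)c2)cc1OCc1ccccc1` | intermediate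
20 | (2Z)-3-[3,5-bis(benzyloxy)-4-{[(1S,2S)-2,6,6-trimethyl-2-(triethylsilyloxy)cyclohexyl]methyl}phenoxy]-3-[3,4-bis(benzyloxy)phenyl]prop-2-enoic acid | `CC1(C)CCC[C@](C)(O[Si](CC)(CC)CC)[C@H]1Cc1c(OCc2ccccc2)cc(O/C(=C\C(=O)O)c2ccc(OCc3ccccc3)c(OCc3ccccc3)c2)cc1OCc1ccccc1` | intermediate
21 | (2Z)-3-[3,5-bis(benzyloxy)-4-{[(1S,2S)-2,6,6-trimethyl-2-(triethylsilyloxy)cyclohexyl]methyl}phenoxy]-3-[3,4-bis(benzyloxy)phenyl]prop-2-enoyl chloride | `CC1(C)CCC[C@](C)(O[Si](CC)(CC)CC)[C@H]1Cc1c(OCc2ccccc2)cc(O/C(=C\C(=O)Cl)c2ccc(OCc3ccccc3)c(OCc3ccccc3)c2)cc1OCc1ccccc1` | intermediate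
22 | 5,7-bis(benzyloxy)-2-[3,4-bis(benzyloxy)phenyl]-6-{[(1S,2S)-2,6,6-trimethyl-2-(triethylsilyloxy)cyclohexyl]methyl}-4H-chromen-4-one | `CC1(C)CCC[C@](C)(O[Si](CC)(CC)CC)[C@H]1Cc1c(OCc2ccccc2)cc2oc(-c3ccc(OCc4ccccc4)c(OCc4ccccc4)c3)cc(=O)c2c1OCc1ccccc1` | intermediate
23 | 5,7-bis(benzyloxy)-2-[3,4-bis(benzyloxy)phenyl]-6-{[(1S,2S)-2-hydroxy-2,6,6-trimethylcyclohexyl]methyl}-4H-chromen-4-one | `CC1(C)CCC[C@](C)(O)[C@H]1Cc1c(OCc2ccccc2)cc2oc(-c3ccc(OCc4ccccc4)c(OCc4ccccc4)c3)cc(=O)c2c1OCc1ccccc1` | intermediate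
24 | 2-(3,4-dihydroxyphenyl)-5,7-dihydroxy-6-{[(1S,2S)-2-hydroxy-2,6,6-trimethylcyclohexyl]methyl}-4H-chromen-4-one | `CC1(C)CCC[C@](C)(O)[C@H]1Cc1c(O)cc2oc(-c3ccc(O)c(O)c3)cc(=O)c2c1O` | target

**Step count and risks**

Total step count: 15. Longest linear sequence: 13 steps (from 1 through steps 1–7 and 10–15).

Steps most likely to fail:

1. Step 5. Methyl transfer to the carbonyl, which is flanked by the twisted 2,6-disubstituted aryl group, may be slow, so that uncatalysed background addition erodes the facial selectivity or the conversion stays low. The fallback gives up asymmetric catalysis for resolution and sets out from 10: addition of MeLi in the presence of CeCl3 (THF, −78 °C) should give the racemic tertiary allylic alcohol rac-(2Z)-2-{[2,6-bis(benzyloxy)-4-(triisopropylsilyloxy)phenyl]methylidene}-1,3,3-trimethylcyclohexan-1-ol F1. Its enantiomers are then separated by preparative chromatography on a polysaccharide carbamate chiral stationary phase; the 1S enantiomer is 11, where the route is rejoined before step 6.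

2. Step 3. The zinc enolate at the neopentyl-like C2 may add too slowly to the electron-rich, doubly ortho-substituted aldehyde, so that proton transfer or retro-aldol cleavage returns the starting ketone and aldehyde. The fallback replaces the aldehyde by an oxocarbenium ion and the metal enolate by a silyl enol ether, and sets out from 5 and 4. Cuprate addition to 5 with trapping by TMSCl/Et3N gives [(3,3-dimethylcyclohex-1-en-1-yl)oxy]trimethylsilane F2. Aldehyde 4 with HC(OMe)3 and catalytic pyridinium p-toluenesulfonate in MeOH gives 1,3-bis(benzyloxy)-2-(dimethoxymethyl)-5-(triisopropylsilyloxy)benzene F3. Their TMSOTf-catalysed Mukaiyama-type coupling (CH2Cl2, −78 °C) gives 2-{[2,6-bis(benzyloxy)-4-(triisopropylsilyloxy)phenyl](methoxy)methyl}-3,3-dimethylcyclohexan-1-one F4. Loss of methanol with DBU then leads to enone 10, where the route is rejoined before step 5.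

3. Step 13. Acylation may stall at the acid chloride, whose push–pull acryloyl group is a weak electrophile, or the HCl set free may strip the silyl ether and ionise the tertiary centre before the ring closes. The fallback forms the same C4–C4a bond with reversed polarity and sets out from 13. Bromination ortho to the phenolic oxygen with NBS (CH2Cl2, −78 °C) gives 3,5-bis(benzyloxy)-2-bromo-4-{[(1S,2S)-2-hydroxy-2,6,6-trimethylcyclohexyl]methyl}phenol F5. Addition to 17 as in step 10 gives methyl (2Z)-3-[3,5-bis(benzyloxy)-2-bromo-4-{[(1S,2S)-2-hydroxy-2,6,6-trimethylcyclohexyl]methyl}phenoxy]-3-[3,4-bis(benzyloxy)phenyl]prop-2-enoate F6. Treatment with t-BuLi (3 equiv, THF, −78 °C) deprotonates the alcohol, exchanges bromine for lithium, and the aryllithium attacks the ester carbonyl (Parham-type cyclisation) with loss of methoxide. This gives 23 directly, where the route is rejoined before step 15.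

**Further compounds**

F1 | step 5 | rac-(2Z)-2-{[2,6-bis(benzyloxy)-4-(triisopropylsilyloxy)phenyl]methylidene}-1,3,3-trimethylcyclohexan-1-ol | `CC1(C)CCCC(C)(O)/C1=C\c1c(OCc2ccccc2)cc(O[Si](C(C)C)(C(C)C)C(C)C)cc1OCc1ccccc1`
F2 | step 3 | [(3,3-dimethylcyclohex-1-en-1-yl)oxy]trimethylsilane | `C[Si](C)(C)OC1=CC(C)(C)CCC1`
F3 | step 3 | 1,3-bis(benzyloxy)-2-(dimethoxymethyl)-5-(triisopropylsilyloxy)benzene | `COC(OC)c1c(OCc2ccccc2)cc(O[Si](C(C)C)(C(C)C)C(C)C)cc1OCc1ccccc1`
F4 | step 3 | 2-{[2,6-bis(benzyloxy)-4-(triisopropylsilyloxy)phenyl](methoxy)methyl}-3,3-dimethylcyclohexan-1-one | `COC(C1C(=O)CCCC1(C)C)c1c(OCc2ccccc2)cc(O[Si](C(C)C)(C(C)C)C(C)C)cc1OCc1ccccc1`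
F5 | step 13 | 3,5-bis(benzyloxy)-2-bromo-4-{[(1S,2S)-2-hydroxy-2,6,6-trimethylcyclohexyl]methyl}phenol | `CC1(C)CCC[C@](C)(O)[C@H]1Cc1c(OCc2ccccc2)cc(O)c(Br)c1OCc1ccccc1`
F6 | step 13 | methyl (2Z)-3-[3,5-bis(benzyloxy)-2-bromo-4-{[(1S,2S)-2-hydroxy-2,6,6-trimethylcyclohexyl]methyl}phenoxy]-3-[3,4-bis(benzyloxy)phenyl]prop-2-enoate | `CC1(C)CCC[C@](C)(O)[C@H]1Cc1c(OCc2ccccc2)cc(O/C(=C\C(=O)OC)c2ccc(OCc3ccccc3)c(OCc3ccccc3)c2)c(Br)c1OCc1ccccc1`
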